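## The problem

The target is a cis-fused bicyclo[5.3.0]decane (a daucane-type hydroazulene). In the numbering used throughout, the five-membered ring is C1(OAc)–C2–C3(CH3)–C9(H)–C10(OH)(iPr) and the seven-membered ring is C3–C4(OH)–C5–C6(CH3)=C7–C8(O-aroyl)–C9. Six stereocentres must be set, (1S,3S,4S,8S,9R,10R) in this numbering: the C3 methyl, H9, the C4 hydroxyl and the C1 and C10 oxygens lie on one face, the C8 ester oxygen and the isopropyl group on the other. C8 and C9 are contiguous with the ring fusion and are best made together. Once the cis-fused bicycle exists, its convex face (the face of H9 and the angular methyl) can steer the C3 methylation and a syn-dioxygenation of C1/C10, but the C4 carbinol and the concave isopropyl group at C10 cannot come from simple convex-face additions. Sensitive features are the allylic 4-hydroxybenzoate at C8 (ionisation, elimination, acyl transfer), the secondary acetate beside a tertiary alcohol, the free phenol, and the C6=C7 alkene, which must not move into conjugation while C4 is a ketone; the C8 oxygen must also not be lost by β-elimination while C10 is a ketone. The enabling feature is the 1,4-diene pattern hidden in the seven-membered ring: C6(CH3)=C7 with its allylic oxygen on C8, the C8–C9 bond, and an oxygen on C4 separated from C6 by the single methylene C5, which is what a cis-1,2-dialkenylcyclopropanol ether (cyclopropane C4–C5–C6) delivers by Cope rearrangement. The price is a hidden geometric problem: the two alkenyl groups are cis on the cyclopropane only if the enol ether it is made from has oxygen and methyl cis, the isomer that direct enolisation of an α-methyl-β-oxygenated ketone disfavours.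

## Retrosynthesis

**Final unmasking (36 from 35 from 34).** No skeletal bond is cut. The phenol and the C4 hydroxyl are carried as silyl ethers and released last with fluoride, which leaves acetate and benzoate alone. The acetate is placed on the secondary C1 hydroxyl of diol 34, where the tertiary C10 hydroxyl cannot compete.

**C1–O and C10–O (34 from 33).** Both bonds are cut back to the C1=C10 alkene. Adding an isopropyl nucleophile to a C10 ketone would enter from the convex face and give the wrong C10 epimer. Syn-dihydroxylation from the convex face puts both oxygens up and leaves isopropyl on the concave face. The forward step must distinguish C1=C10 from C6=C7, so the deactivating allylic ester is installed first: 33 from alcohol 29 and acid 32 (from 30), and 29 from PMB ether 28.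

**C10–isopropyl (28 from 27 from 25).** The bond is cut to enol triflate 27, made from ketone 25. This needs kinetic enolisation toward C1 and not toward the ring-fusion C9–H, whose enolate could expel the C8 ether.

**Functional-group adjustments (25 from 24 from 23 from 22).** Ketal removal, silylation and reduction of the C4 ketone. The C4 carbinol needs hydride from the concave face, so reagent control is asked for.

**C3–CH3 (22 from 20 via 21).** The angular methyl is cut back to the C3=C4 silyl enol ether. The corresponding ketone would enolise toward the doubly activated C5, so only the enol ether gives the regiodefined enolate. The forward step must methylate on the face of H9.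

**C8–C9 and the seven-membered ring (20 from 19).** This is the key cut. Neighbouring cuts (ring-closing metathesis at C6=C7, aldol or alkylation closure at C8–C9) would need C8 and C9 set separately. The [3,3] shift makes both from one enantiopure cyclopropane and leaves the C3=C4 enol ether needed for the methylation. The precursor is a monocyclic cyclopentene carrying a trisubstituted cyclopropane; it needs cis alkenyl groups and an (E)-enol ether.

**C7=C8 (19 from 13 and 17).** Wittig alkoxymethylenation of the non-enolisable cyclopropane aldehyde 13. The PMB group on the ylide (17, from 14 via 15) is chosen because it can later be removed oxidatively in the presence of silyl ethers and alkenes.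

**Cyclopropane bonds C4–C5 and C5–C6 (13 from 12 from 11).** Methylene transfer to the enol ether alkene of allylic alcohol 11, directed and made enantioselective by the hydroxyl group. A carbene route adding C6 to a siloxydiene would need an oxygenated vinyl diazo compound and has no handle for face control.

**Enol ether geometry (11 from 10 from 9).** Enolising the saturated α-methyl ketone was rejected: allylic strain and chelation both put the enolate oxygen cis to the CH2O arm. That leads to the trans-dialkenylcyclopropane, which rearranges only after diradical epimerisation and loses enantiopurity. Cutting O–Si and the methyl C–H together back to the α-methylene ketone 9 solves this: 1,4-hydrosilylation through the s-cis enone places oxygen and the new methyl cis.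

**C3–C4 and the building blocks (9 from 8 from 3 and 6).** The vinyllithium from bromo ketal 3 (from dione 1 via 2) adds to enal 6 (from diol 4 via 5). All are simple achiral pieces.

## Roads not taken

Alternative 1: The cut is C9–C10. A chiral triazolium-derived carbene turns the aldehyde of the achiral dienone A1 into an acyl anion equivalent that adds to one enone β-carbon (desymmetrising Stetter reaction), giving the cis-fused hydrindenedione A2. Its merit is real: one catalytic step from a substrate two or three steps from p-cresol sets the quaternary C3 and the cis ring fusion without an angular alkylation or a stoichiometric chiral reagent. In that respect it beats the chosen plan. Its weakness is that A2 is a six-membered enone. The target needs a one-carbon ring expansion with regiocontrol, a methyl group at C6, and oxygens at C4 and C8, and nothing in A2 directs these. The chosen plan sets against this a seven-membered ring that arrives with C4–O, C6–CH3, C6=C7 and C8–O already in place.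

Alternative 2: The cut is C2–C3 and C9–C10. Dichloroketene adds suprafacially to the trisubstituted alkene of cycloheptene A3, anti to both allylic silyloxy groups, to give the dichlorocyclobutanone A4; one-carbon ring expansion and dechlorination would follow. The cis fusion is guaranteed, the regiochemistry is reliable, and the quaternary C3 is made without enolate chemistry, which is better than step 15 below. Against it: A3 must itself be made enantiopure; C8 arrives epimeric to the target and needs an invertive esterification beside the ring fusion. Most seriously, A4 has a saturated C5–C7 chain, so the C6 methyl and the C6=C7 alkene would have to be introduced with no handle. The C1 oxygenation and C10 isopropylation remain as in the chosen plan.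

Alternative 3: The cut is C3–C9 and C4–C5. [Rh(CO)2Cl]2 cycloisomerises the allenyl (siloxyvinyl)cyclopropane A5 in a (5+2) cycloaddition to A6, closing both rings at once. It is the most convergent of the four: the quaternary C3 and the C1/C10 diol with its isopropyl group are in place, so the angular methylation, isopropyl coupling and chemoselective dihydroxylation of the chosen plan (steps 15, 19, 20, 24) are avoided. Its weak points are the substrate and the aftermath. A5 needs three stereocentres, one a tertiary carbinol, made beforehand. The quaternary centre and the ring fusion rest on tether diastereocontrol with a 1,1-disubstituted allene terminus. A6 carries its unsaturation as a C7=C8 enol ether with C6 sp3 and C4 as a methylene, so an enone-forming oxidation, a 1,2-reduction to set C8 and an oxidative cleavage followed by the same C4 reduction problem are still needed. The chosen plan sets C8 and C9 together by stereospecific transfer and starts from achiral pieces.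

Key step: step 14

Remark: the target is taken exactly as drawn (C3 methyl and H9 cis), and the facial sense of the dioxaborolane-mediated cyclopropanation is assigned by analogy with cinnamyl alcohol. Bicyclo[5.3.0]decane names use the route locants C1–C10 defined above, not von Baeyer locants.

## Route

Step 1
Reactants: 1 cyclopentane-1,3-dione
Product: 2 3-bromocyclopent-2-en-1-one
Conditions: PPh3, Br2, Et3N, PhH, 0 °C → rt
Reagents that add atoms: bromine, BrBr
Why: The enol oxygen of the vinylogous acid is activated as an oxyphosphonium ion and displaced by bromide (addition–elimination), the standard route to β-bromo enones.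

Step 2
Reactants: 2 3-bromocyclopent-2-en-1-one
Product: 3 7-bromo-1,4-dioxaspiro[4.4]non-6-ene
Conditions: (Me3SiOCH2)2, Me3SiOTf (cat.), CH2Cl2, −78 → −20 °C; pyridine
Reagents that add atoms: 1,2-bis(trimethylsilyloxy)ethane, C[Si](C)(C)OCCO[Si](C)(C)C
Why: Noyori ketalisation under aprotic low-temperature conditions protects the enone carbonyl without moving the double bond.

Step 3
Reactants: 4 2-methylidenepropane-1,3-diol
Product: 5 2-(hydroxymethyl)prop-2-en-1-yl 2,2-dimethylpropanoate
Conditions: tBuCOCl (0.9 equiv), pyridine, CH2Cl2, 0 °C (diol in excess)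
Reagents that add atoms: pivaloyl chloride, CC(C)(C)C(=O)Cl
Why: Statistical monoacylation of a symmetrical diol; the pivalate survives organolithium addition at low temperature and is later removed reductively.

Step 4
Reactants: 5 2-(hydroxymethyl)prop-2-en-1-yl 2,2-dimethylpropanoate
Product: 6 2-formylprop-2-en-1-yl 2,2-dimethylpropanoate
Conditions: MnO2, CH2Cl2, rt
Reagents that add atoms: none
Why: Allylic alcohol oxidation on MnO2 stops at the enal and leaves the ester untouched.

Step 5
Reactants: 3 7-bromo-1,4-dioxaspiro[4.4]non-6-ene; 6 2-formylprop-2-en-1-yl 2,2-dimethylpropanoate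
Product: 8 2-[(1,4-dioxaspiro[4.4]non-6-en-7-yl)(hydroxy)methyl]prop-2-en-1-yl 2,2-dimethylpropanoate (racemic), via vinyllithium 7 (not isolated)
Conditions: tBuLi (2 equiv), THF, −78 °C; then 6, −78 °C
Reagents that add atoms: none
Why: Bromine–lithium exchange gives the β-acylvinyl anion equivalent 7, which adds 1,2 to the aldehyde much faster than it attacks the hindered pivalate; the new carbinol centre is removed in step 6.

Step 6
Reactants: 8 2-[(1,4-dioxaspiro[4.4]non-6-en-7-yl)(hydroxy)methyl]prop-2-en-1-yl 2,2-dimethylpropanoate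
Product: 9 2-(1,4-dioxaspiro[4.4]non-6-ene-7-carbonyl)prop-2-en-1-yl 2,2-dimethylpropanoate
Conditions: MnO2, CH2Cl2, rt; used at once
Reagents that add atoms: none
Why: Neutral oxidation of a doubly allylic alcohol, so the cross-conjugated dienone sees neither acid (Nazarov cyclisation) nor base (Michael addition).

Step 7
Reactants: 9 2-(1,4-dioxaspiro[4.4]non-6-ene-7-carbonyl)prop-2-en-1-yl 2,2-dimethylpropanoate
Product: 10 (2E)-3-(1,4-dioxaspiro[4.4]non-6-en-7-yl)-2-methyl-3-(triethylsilyloxy)prop-2-en-1-yl 2,2-dimethylpropanoate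
Conditions: Et3SiH, RhCl(PPh3)3 (2 mol %), PhH, 50 °C
Reagents that add atoms: triethylsilane, CC[SiH](CC)CC
Why: Rhodium-catalysed 1,4-hydrosilylation of an enone: Si–H adds across oxygen and the terminal CH2 of the s-cis enone through a 1-siloxyallyl rhodium hydride with oxygen anti, so O–Si and the new methyl end up cis and the ring is cis to CH2OPiv (E); the unsubstituted methylene terminus reacts in preference to the β-substituted ring enone.

Step 8
Reactants: 10 (2E)-3-(1,4-dioxaspiro[4.4]non-6-en-7-yl)-2-methyl-3-(triethylsilyloxy)prop-2-en-1-yl 2,2-dimethylpropanoate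
Product: 11 (2E)-3-(1,4-dioxaspiro[4.4]non-6-en-7-yl)-2-methyl-3-(triethylsilyloxy)prop-2-en-1-ol
Conditions: iBu2AlH, CH2Cl2, −78 °C; Rochelle salt
Reagents that add atoms: none
Why: Reductive ester cleavage at low temperature leaves the silyl enol ether and ketal intact; because O–Si is trans to CH2OH, silyl migration is geometrically impossible.

Step 9
Reactants: 11 (2E)-3-(1,4-dioxaspiro[4.4]non-6-en-7-yl)-2-methyl-3-(triethylsilyloxy)prop-2-en-1-ol
Product: 12 [(1S,2S)-2-(1,4-dioxaspiro[4.4]non-6-en-7-yl)-1-methyl-2-(triethylsilyloxy)cyclopropyl]methanol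
Conditions: Et2Zn, CH2I2, MeOCH2CH2OMe, CH2Cl2, −10 °C; (4S,5S)-2-butyl-N,N,N′,N′-tetramethyl-1,3,2-dioxaborolane-4,5-dicarboxamide (1.2 equiv); → rt
Reagents that add atoms: diiodomethane, ICI
Why: Charette asymmetric Simmons–Smith cyclopropanation: the zinc alkoxide of 11 binds the chiral dioxaborolane and Zn(CH2I)2, so methylene is delivered only to the proximal electron-rich enol ether alkene and to the face set by the (4S,5S) ligand; the cis relation of the ring and CH2OH is copied stereospecifically from the E alkene.

Step 10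
Reactants: 12 [(1S,2S)-2-(1,4-dioxaspiro[4.4]non-6-en-7-yl)-1-methyl-2-(triethylsilyloxy)cyclopropyl]methanol
Product: 13 (1R,2S)-2-(1,4-dioxaspiro[4.4]non-6-en-7-yl)-1-methyl-2-(triethylsilyloxy)cyclopropane-1-carbaldehyde
Conditions: Dess–Martin periodinane, NaHCO3, CH2Cl2, 0 °C
Reagents that add atoms: none
Why: Buffered Dess–Martin oxidation; the aldehyde has no α-hydrogen, and the donor–acceptor cyclopropane stays closed while its oxygen is silylated.

Step 11
Reactants: 14 (4-methoxyphenyl)methanol
Product: 15 1-methoxy-4-{[(methylsulfanyl)methoxy]methyl}benzene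
Conditions: NaH, NaI (cat.), ClCH2SMe, MeOCH2CH2OMe, 0 °C → rt
Reagents that add atoms: chloromethyl methyl sulfide, CSCCl
Why: Williamson O-alkylation of the alkoxide with an activated chloride under iodide catalysis.

Step 12
Reactants: 15 1-methoxy-4-{[(methylsulfanyl)methoxy]methyl}benzene
Product: 17 {[(4-methoxybenzyl)oxy]methyl}triphenylphosphonium chloride, via chloromethyl ether 16 (not isolated)
Conditions: SO2Cl2, CH2Cl2, −78 °C → rt; evaporate; PPh3, PhH, rt
Reagents that add atoms: sulfuryl chloride, ClS(Cl)(=O)=O; triphenylphosphine, c1ccc(cc1)P(c1ccccc1)c1ccccc1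
Why: Chlorinolysis of the O,S-acetal gives the chloromethyl ether 16, which quaternises PPh3 by SN2 displacement.

Step 13
Reactants: 13 (1R,2S)-2-(1,4-dioxaspiro[4.4]non-6-en-7-yl)-1-methyl-2-(triethylsilyloxy)cyclopropane-1-carbaldehyde; 17 {[(4-methoxybenzyl)oxy]methyl}triphenylphosphonium chloride
Product: 19 7-[(1S,2S)-2-{(E)-2-[(4-methoxybenzyl)oxy]ethenyl}-2-methyl-1-(triethylsilyloxy)cyclopropyl]-1,4-dioxaspiro[4.4]non-6-ene, via ylide 18 (not isolated)
Conditions: KN(SiMe3)2, THF, −78 → 0 °C; cold work-up, kept cold
Reagents that add atoms: none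
Why: Wittig alkoxymethylenation of a non-enolisable α-quaternary aldehyde; a mixture enriched in the E enol ether is expected, and any Z isomer is inert at the temperature of step 14 and is removed after it.

Step 14
Reactants: 19 7-[(1S,2S)-2-{(E)-2-[(4-methoxybenzyl)oxy]ethenyl}-2-methyl-1-(triethylsilyloxy)cyclopropyl]-1,4-dioxaspiro[4.4]non-6-ene
Product: 20 (8S,9R)-8-(4-methoxybenzyloxy)-6-methyl-4-(triethylsilyloxy)bicyclo[5.3.0]deca-3,6-dien-10-one ethylene ketal (H8 and H9 cis)
Conditions: PhH, 60 °C, base-washed glassware, trace Et3N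
Reagents that add atoms: none
Why: Concerted [3,3] sigmatropic (Cope) rearrangement of a cis-1,2-dialkenylcyclopropane, driven by release of three-membered-ring strain; the closest known type is the cycloheptadiene annulation of cis-1-alkenyl-2-vinylcyclopropanol silyl ethers. Both alkenes must lie over the cyclopropane (boat-shaped six-centre transition state), so the seven-membered ring is closed by the new C8–C9 σ bond between the two alkene termini while the C4–C6 bond opens, a pericyclic three-to-seven ring expansion without ionic or radical intermediates that leaves the C3=C4 silyl enol ether and the C6=C7 alkene. C9 is set by the face of the cyclopentene that the boat presents to the vinyl terminus, which is fixed by the (S) cyclopropane carbon C4. C8 is set by the (E)-enol ether, which keeps the PMB-oxy group exo, so H8 and H9 end up cis and the C8 oxygen lies on the side of C10; its absolute sense comes from cyclopropane carbon C6. The step needs cis alkenyl groups (secured by the geometry of 10 and the stereospecific cyclopropanation), the E enol ether (a Z alkoxy group would point at the ring CH2 and react far more slowly) and exclusion of acid, which would hydrolyse both enol ethers. The C6 methyl is cis to the silyloxy group and not to an alkenyl group, so a competing homodienyl 1,5-hydrogen shift is not available.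

Step 15
Reactants: 20 (8S,9R)-8-(4-methoxybenzyloxy)-6-methyl-4-(triethylsilyloxy)bicyclo[5.3.0]deca-3,6-dien-10-one ethylene ketal
Product: 22 (3S,8S,9R)-8-(4-methoxybenzyloxy)-3,6-dimethylbicyclo[5.3.0]dec-6-ene-4,10-dione 10-ethylene ketal (cis-fused), via lithium enolate 21 (not isolated)
Conditions: MeLi, THF, 0 °C → rt; then MeI (excess), DMPU, −78 → −20 °C
Reagents that add atoms: iodomethane, CI
Why: Si–O cleavage by MeLi regenerates the regiodefined tetrasubstituted enolate 21, which is C-methylated at C3 on the face of H9, anti to the C8 ether, giving the cis ring fusion; excess MeI at low temperature limits proton transfer to the acidic C5 position.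

Step 16
Reactants: 22 (3S,8S,9R)-8-(4-methoxybenzyloxy)-3,6-dimethylbicyclo[5.3.0]dec-6-ene-4,10-dione 10-ethylene ketal
Product: 23 (3S,4S,8S,9R)-4-hydroxy-8-(4-methoxybenzyloxy)-3,6-dimethylbicyclo[5.3.0]dec-6-en-10-one ethylene ketal (OH cis to the C3 methyl)
Conditions: (R)-2-methyl-CBS-oxazaborolidine (0.3 equiv), catecholborane, PhMe, −78 → −40 °C
Reagents that add atoms: none
Why: Corey–Bakshi–Shibata reduction: quaternary C3 and the C5 methylene are well differentiated as large and small groups, and the (R)-oxazaborolidine delivers hydride to the face giving the (4S) carbinol; catecholborane at low temperature avoids hydroboration of C6=C7 and keeps the β,γ-enone from conjugating.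

Step 17
Reactants: 23 (3S,4S,8S,9R)-4-hydroxy-8-(4-methoxybenzyloxy)-3,6-dimethylbicyclo[5.3.0]dec-6-en-10-one ethylene ketal
Product: 24 (3S,4S,8S,9R)-4-(tert-butyldimethylsilyloxy)-8-(4-methoxybenzyloxy)-3,6-dimethylbicyclo[5.3.0]dec-6-en-10-one ethylene ketal
Conditions: tBuMe2SiOTf, 2,6-lutidine, CH2Cl2, −78 → 0 °C
Reagents that add atoms: tert-butyldimethylsilyl trifluoromethanesulfonate, CC(C)(C)[Si](C)(C)OS(=O)(=O)C(F)(F)F
Why: The silyl triflate silylates the hindered neopentyl-type alcohol; low temperature and a hindered base keep the dioxolane intact.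

Step 18
Reactants: 24 (3S,4S,8S,9R)-4-(tert-butyldimethylsilyloxy)-8-(4-methoxybenzyloxy)-3,6-dimethylbicyclo[5.3.0]dec-6-en-10-one ethylene ketal
Product: 25 (3S,4S,8S,9R)-4-(tert-butyldimethylsilyloxy)-8-(4-methoxybenzyloxy)-3,6-dimethylbicyclo[5.3.0]dec-6-en-10-one
Conditions: pyridinium 4-toluenesulfonate (cat.), acetone/H2O, 40 °C
Reagents that add atoms: water, O
Why: Mild acid-catalysed ketal hydrolysis; the PMB and hindered silyl ethers tolerate it, and the mildness guards against C9 epimerisation and β-elimination of the C8 ether.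

Step 19
Reactants: 25 (3S,4S,8S,9R)-4-(tert-butyldimethylsilyloxy)-8-(4-methoxybenzyloxy)-3,6-dimethylbicyclo[5.3.0]dec-6-en-10-one
Product: 27 (3S,4S,8S,9R)-4-(tert-butyldimethylsilyloxy)-8-(4-methoxybenzyloxy)-3,6-dimethylbicyclo[5.3.0]deca-1(10),6-dien-10-yl trifluoromethanesulfonate, via lithium enolate 26 (not isolated)
Conditions: LiN(iPr)2, THF, −78 °C; then PhNTf2, −78 → 0 °C
Reagents that add atoms: N-phenylbis(trifluoromethanesulfonimide), O=S(=O)(N(c1ccccc1)S(=O)(=O)C(F)(F)F)C(F)(F)F
Why: Kinetic deprotonation at the less hindered C1 methylene (not the ring-fusion C9–H) and O-sulfonylation of enolate 26 give the less substituted enol triflate; C9 is then no longer epimerisable.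

Step 20
Reactants: 27 (3S,4S,8S,9R)-4-(tert-butyldimethylsilyloxy)-8-(4-methoxybenzyloxy)-3,6-dimethylbicyclo[5.3.0]deca-1(10),6-dien-10-yl trifluoromethanesulfonate
Product: 28 (3S,4S,8S,9R)-4-(tert-butyldimethylsilyloxy)-10-isopropyl-8-(4-methoxybenzyloxy)-3,6-dimethylbicyclo[5.3.0]deca-1(10),6-diene
Conditions: iPrMgCl, Fe(acac)3 (5 mol %), THF/N-methylpyrrolidone, −30 → 0 °C
Reagents that add atoms: isopropylmagnesium chloride, CC(C)[Mg]Cl
Why: Iron-catalysed Kumada-type coupling of an alkenyl triflate with a secondary alkyl Grignard reagent is fast at low temperature and less prone to isopropyl-to-propyl isomerisation than palladium catalysis.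

Step 21
Reactants: 28 (3S,4S,8S,9R)-4-(tert-butyldimethylsilyloxy)-10-isopropyl-8-(4-methoxybenzyloxy)-3,6-dimethylbicyclo[5.3.0]deca-1(10),6-diene
Product: 29 (3S,4S,8S,9R)-4-(tert-butyldimethylsilyloxy)-10-isopropyl-3,6-dimethylbicyclo[5.3.0]deca-1(10),6-dien-8-ol
Conditions: DDQ (1.1 equiv), CH2Cl2/pH 7 buffer, 0 °C
Reagents that add atoms: none
Why: Oxidative PMB cleavage (benzylic hydride abstraction, then hydrolysis of the oxocarbenium ion); the silyl ether and alkenes are inert, and the reagent is limited to avoid oxidising the allylic alcohol.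

Step 22
Reactants: 30 4-hydroxybenzoic acid
Product: 32 4-(tert-butyldimethylsilyloxy)benzoic acid, via silyl ester 31 (not isolated)
Conditions: tBuMe2SiCl (2.2 equiv), imidazole, DMF, rt; then K2CO3 (cat.), MeOH, rt
Reagents that add atoms: tert-butyldimethylsilyl chloride, CC(C)(C)[Si](C)(C)Cl
Why: Both hydroxyl groups are silylated, and the labile silyl ester is then cleaved selectively by methanolysis, leaving the aryl silyl ether.

Step 23
Reactants: 29 (3S,4S,8S,9R)-4-(tert-butyldimethylsilyloxy)-10-isopropyl-3,6-dimethylbicyclo[5.3.0]deca-1(10),6-dien-8-ol; 32 4-(tert-butyldimethylsilyloxy)benzoic acid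
Product: 33 (3S,4S,8S,9R)-4-(tert-butyldimethylsilyloxy)-10-isopropyl-3,6-dimethylbicyclo[5.3.0]deca-1(10),6-dien-8-yl 4-(tert-butyldimethylsilyloxy)benzoate
Conditions: EDC·HCl, 4-(dimethylamino)pyridine, CH2Cl2, rt
Reagents that add atoms: none
Why: Steglich esterification of the allylic secondary alcohol proceeds with retention at C8.

Step 24
Reactants: 33 (3S,4S,8S,9R)-4-(tert-butyldimethylsilyloxy)-10-isopropyl-3,6-dimethylbicyclo[5.3.0]deca-1(10),6-dien-8-yl 4-(tert-butyldimethylsilyloxy)benzoate
Product: 34 (1S,3S,4S,8S,9R,10R)-4-(tert-butyldimethylsilyloxy)-1,10-dihydroxy-10-isopropyl-3,6-dimethylbicyclo[5.3.0]dec-6-en-8-yl 4-(tert-butyldimethylsilyloxy)benzoate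
Conditions: OsO4 (5 mol %), N-methylmorpholine N-oxide, acetone/H2O, 0 °C → rt
Reagents that add atoms: N-methylmorpholine N-oxide (oxygen, relayed by OsO4), C[N+]1([O-])CCOCC1; water, O
Why: Catalytic syn-dihydroxylation: OsO4 should attack the more electron-rich C1=C10 alkene (C6=C7 is deactivated by the allylic ester) from the convex face, anti to the C8 ester, setting C1 and C10 together as the cis-diol with isopropyl on the concave face.

Step 25
Reactants: 34 (1S,3S,4S,8S,9R,10R)-4-(tert-butyldimethylsilyloxy)-1,10-dihydroxy-10-isopropyl-3,6-dimethylbicyclo[5.3.0]dec-6-en-8-yl 4-(tert-butyldimethylsilyloxy)benzoate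
Product: 35 (1S,3S,4S,8S,9R,10R)-1-acetoxy-4-(tert-butyldimethylsilyloxy)-10-hydroxy-10-isopropyl-3,6-dimethylbicyclo[5.3.0]dec-6-en-8-yl 4-(tert-butyldimethylsilyloxy)benzoate
Conditions: Ac2O, pyridine, 4-(dimethylamino)pyridine (cat.), CH2Cl2, 0 °C
Reagents that add atoms: acetic anhydride, CC(=O)OC(C)=O
Why: Nucleophile-catalysed acetylation of the secondary C1 hydroxyl; the tertiary C10 hydroxyl does not react under these conditions.

Step 26
Reactants: 35 (1S,3S,4S,8S,9R,10R)-1-acetoxy-4-(tert-butyldimethylsilyloxy)-10-hydroxy-10-isopropyl-3,6-dimethylbicyclo[5.3.0]dec-6-en-8-yl 4-(tert-butyldimethylsilyloxy)benzoate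
Product: 36 (1S,3S,4S,8S,9R,10R)-1-acetoxy-4,10-dihydroxy-10-isopropyl-3,6-dimethylbicyclo[5.3.0]dec-6-en-8-yl 4-hydroxybenzoate
Conditions: HF·pyridine, pyridine, THF, 0 °C → rt
Reagents that add atoms: none
Why: Buffered fluoride cleaves the aryl and the secondary silyl ethers while acetate, allylic benzoate and tertiary alcohol are untouched and acyl migration is not promoted.

## Compound list

1 | cyclopentane-1,3-dione | O=C1CCC(=O)C1 | starting material
2 | 3-bromocyclopent-2-en-1-one | O=C1CCC(Br)=C1 | intermediate
3 | 7-bromo-1,4-dioxaspiro[4.4]non-6-ene | BrC1=CC2(CC1)OCCO2 | intermediate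
4 | 2-methylidenepropane-1,3-diol | C=C(CO)CO | starting material
5 | 2-(hydroxymethyl)prop-2-en-1-yl 2,2-dimethylpropanoate | C=C(CO)COC(=O)C(C)(C)C | intermediate
6 | 2-formylprop-2-en-1-yl 2,2-dimethylpropanoate | C=C(C=O)COC(=O)C(C)(C)C | intermediate
7 | (1,4-dioxaspiro[4.4]non-6-en-7-yl)lithium | [Li]C1=CC2(CC1)OCCO2 | intermediate
8 | 2-[(1,4-dioxaspiro[4.4]non-6-en-7-yl)(hydroxy)methyl]prop-2-en-1-yl 2,2-dimethylpropanoate, racemic | C=C(COC(=O)C(C)(C)C)C(O)C1=CC2(CC1)OCCO2 | intermediate
9 | 2-(1,4-dioxaspiro[4.4]non-6-ene-7-carbonyl)prop-2-en-1-yl 2,2-dimethylpropanoate | C=C(COC(=O)C(C)(C)C)C(=O)C1=CC2(CC1)OCCO2 | intermediate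
10 | (2E)-3-(1,4-dioxaspiro[4.4]non-6-en-7-yl)-2-methyl-3-(triethylsilyloxy)prop-2-en-1-yl 2,2-dimethylpropanoate (ring cis to CH2O, O–Si cis to CH3) | C1COC2(O1)CCC(=C2)/C(O[Si](CC)(CC)CC)=C(/C)COC(=O)C(C)(C)C | intermediate
11 | (2E)-3-(1,4-dioxaspiro[4.4]non-6-en-7-yl)-2-methyl-3-(triethylsilyloxy)prop-2-en-1-ol | C1COC2(O1)CCC(=C2)/C(O[Si](CC)(CC)CC)=C(/C)CO | intermediate
12 | [(1S,2S)-2-(1,4-dioxaspiro[4.4]non-6-en-7-yl)-1-methyl-2-(triethylsilyloxy)cyclopropyl]methanol (ring cis to CH2OH) | C1COC2(O1)CCC(=C2)[C@@]3(O[Si](CC)(CC)CC)C[C@@]3(C)CO | intermediate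
13 | (1R,2S)-2-(1,4-dioxaspiro[4.4]non-6-en-7-yl)-1-methyl-2-(triethylsilyloxy)cyclopropane-1-carbaldehyde | C1COC2(O1)CCC(=C2)[C@@]3(O[Si](CC)(CC)CC)C[C@@]3(C)C=O | intermediate
14 | (4-methoxyphenyl)methanol | COc1ccc(CO)cc1 | starting material
15 | 1-methoxy-4-{[(methylsulfanyl)methoxy]methyl}benzene | COc1ccc(COCSC)cc1 | intermediate
16 | 1-[(chloromethoxy)methyl]-4-methoxybenzene | COc1ccc(COCCl)cc1 | intermediate
17 | {[(4-methoxybenzyl)oxy]methyl}triphenylphosphonium chloride | COc1ccc(COC[P+](c2ccccc2)(c2ccccc2)c2ccccc2)cc1.[Cl-] | intermediate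
18 | {[(4-methoxybenzyl)oxy]methylidene}triphenylphosphorane | COc1ccc(COC=P(c2ccccc2)(c2ccccc2)c2ccccc2)cc1 | intermediate
19 | 7-[(1S,2S)-2-{(E)-2-[(4-methoxybenzyl)oxy]ethenyl}-2-methyl-1-(triethylsilyloxy)cyclopropyl]-1,4-dioxaspiro[4.4]non-6-ene (alkenyl groups cis) | C1COC2(O1)CCC(=C2)[C@@]3(O[Si](CC)(CC)CC)C[C@@]3(C)/C=C/OCc4ccc(OC)cc4 | intermediate
20 | (8S,9R)-8-(4-methoxybenzyloxy)-6-methyl-4-(triethylsilyloxy)bicyclo[5.3.0]deca-3,6-dien-10-one ethylene ketal (route locants; H8/H9 cis) | C1CC2=C(O[Si](CC)(CC)CC)CC(C)=C[C@H](OCc3ccc(OC)cc3)[C@@H]2C14OCCO4 | intermediate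
21 | lithium C3=C4 enolate corresponding to 20 | C1CC2=C(O[Li])CC(C)=C[C@H](OCc3ccc(OC)cc3)[C@@H]2C14OCCO4 | intermediate
22 | (3S,8S,9R)-8-(4-methoxybenzyloxy)-3,6-dimethylbicyclo[5.3.0]dec-6-ene-4,10-dione 10-ethylene ketal (C3 methyl cis to H9) | C1C[C@]2(C)C(=O)CC(C)=C[C@H](OCc3ccc(OC)cc3)[C@@H]2C14OCCO4 | intermediate
23 | (3S,4S,8S,9R)-4-hydroxy-8-(4-methoxybenzyloxy)-3,6-dimethylbicyclo[5.3.0]dec-6-en-10-one ethylene ketal (OH cis to C3 methyl) | C1C[C@]2(C)[C@@H](O)CC(C)=C[C@H](OCc3ccc(OC)cc3)[C@@H]2C14OCCO4 | intermediate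
24 | C4 tert-butyldimethylsilyl ether of 23 | C1C[C@]2(C)[C@@H](O[Si](C)(C)C(C)(C)C)CC(C)=C[C@H](OCc3ccc(OC)cc3)[C@@H]2C14OCCO4 | intermediate
25 | (3S,4S,8S,9R)-4-(tert-butyldimethylsilyloxy)-8-(4-methoxybenzyloxy)-3,6-dimethylbicyclo[5.3.0]dec-6-en-10-one | C1C[C@]2(C)[C@@H](O[Si](C)(C)C(C)(C)C)CC(C)=C[C@H](OCc3ccc(OC)cc3)[C@@H]2C1=O | intermediate
26 | lithium C1=C10 enolate of 25 | [Li]OC1=CC[C@]2(C)[C@@H](O[Si](C)(C)C(C)(C)C)CC(C)=C[C@H](OCc3ccc(OC)cc3)[C@H]12 | intermediate
27 | C1=C10 enol trifluoromethanesulfonate of 25 | FC(F)(F)S(=O)(=O)OC1=CC[C@]2(C)[C@@H](O[Si](C)(C)C(C)(C)C)CC(C)=C[C@H](OCc3ccc(OC)cc3)[C@H]12 | intermediate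
28 | (3S,4S,8S,9R)-4-(tert-butyldimethylsilyloxy)-10-isopropyl-8-(4-methoxybenzyloxy)-3,6-dimethylbicyclo[5.3.0]deca-1(10),6-diene | CC(C)C1=CC[C@]2(C)[C@@H](O[Si](C)(C)C(C)(C)C)CC(C)=C[C@H](OCc3ccc(OC)cc3)[C@H]12 | intermediate
29 | (3S,4S,8S,9R)-4-(tert-butyldimethylsilyloxy)-10-isopropyl-3,6-dimethylbicyclo[5.3.0]deca-1(10),6-dien-8-ol | CC(C)C1=CC[C@]2(C)[C@@H](O[Si](C)(C)C(C)(C)C)CC(C)=C[C@H](O)[C@H]12 | intermediate
30 | 4-hydroxybenzoic acid | OC(=O)c1ccc(O)cc1 | starting material
31 | tert-butyldimethylsilyl 4-(tert-butyldimethylsilyloxy)benzoate | CC(C)(C)[Si](C)(C)OC(=O)c1ccc(O[Si](C)(C)C(C)(C)C)cc1 | intermediate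
32 | 4-(tert-butyldimethylsilyloxy)benzoic acid | OC(=O)c1ccc(O[Si](C)(C)C(C)(C)C)cc1 | intermediate
33 | C8 4-(tert-butyldimethylsilyloxy)benzoate of 29 | CC(C)C1=CC[C@]2(C)[C@@H](O[Si](C)(C)C(C)(C)C)CC(C)=C[C@H](OC(=O)c3ccc(O[Si](C)(C)C(C)(C)C)cc3)[C@H]12 | intermediate
34 | (1S,10R) cis-diol from 33 (both OH on the face of H9 and the C3 methyl) | O[C@H]1C[C@]2(C)[C@@H](O[Si](C)(C)C(C)(C)C)CC(C)=C[C@H](OC(=O)c3ccc(O[Si](C)(C)C(C)(C)C)cc3)[C@@H]2[C@]1(O)C(C)C | intermediate
35 | C1 acetate of 34 | CC(=O)O[C@H]1C[C@]2(C)[C@@H](O[Si](C)(C)C(C)(C)C)CC(C)=C[C@H](OC(=O)c3ccc(O[Si](C)(C)C(C)(C)C)cc3)[C@@H]2[C@]1(O)C(C)C | intermediate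
36 | (1S,3S,4S,8S,9R,10R)-1-acetoxy-4,10-dihydroxy-10-isopropyl-3,6-dimethylbicyclo[5.3.0]dec-6-en-8-yl 4-hydroxybenzoate (route locants) | CC(=O)O[C@H]1C[C@]2(C)[C@@H](O)CC(C)=C[C@H](OC(=O)c3ccc(O)cc3)[C@@H]2[C@]1(O)C(C)C | target

## Step count and weak points

Total: 26 steps. Longest linear sequence: 21 steps (1, 2, 5–10, 13–21, 23–26). Side branches: steps 3–4 (enal 6), 11–12 (phosphonium salt 17) and 22 (acid 32).

**Step 14 (key step).** The most likely failure is a sluggish rearrangement of the crowded cyclopropane (quaternary C6, fully substituted C3). It would then need temperatures at which the C4–C6 bond opens to a diradical, with one-centre epimerisation, loss of enantiopurity and formation of the trans isomer. Fallback: use the oxyanion-accelerated variant. Starting from 19, an anhydrous fluoride source (Bu4N+ Ph3SiF2−, THF, −40 °C) removes the silyl group to give the tetrabutylammonium cyclopropanolate F1. This should rearrange well below room temperature to the tetrabutylammonium enolate F2, which is methylated in the same flask with MeI and rejoins the route at 22.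

**Step 7.** The risk is loss of geometric control through syn–anti isomerisation of the siloxyallyl rhodium intermediate, or competing 1,2-hydrosilylation. Either would erode the cis relation needed in 19. Fallback: starting from 9, conjugate reduction with LiBH(sBu)3 (THF, −78 °C) gives the saturated ketone F3. Soft enolisation (Et3SiOTf, Et3N) gives 10 together with its geometric isomer F4; these are separated, and F4 is hydrolysed back to F3 and recycled. The sequence rejoins at 10.

**Step 13.** The risk is poor E/Z selectivity in the alkoxymethylenation, which halves the material that can rearrange. Fallback: starting from 13, a boron-Wittig reaction (CH2(Bpin)2, lithium 2,2,6,6-tetramethylpiperidide) gives the (E)-alkenylboronate F5. Stereoretentive Chan–Lam-type etherification with alcohol 14 (Cu(OAc)2, Et3N, rt) then gives 19.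

**Step 15.** The risk is proton transfer from the product, whose C5 hydrogens are both α to the ketone and allylic, to the hindered enolate, leading to over-methylation at C5 and recovered unmethylated ketone. Fallback: starting from 20, cyclopropanation of the silyl enol ether (Et2Zn, CH2I2) on the convex face gives the siloxycyclopropane F6. Mild base (K2CO3, MeOH) opens it to the C3-methyl ketone, rejoining at 22 without a free enolate.

**Step 16.** The risk is a mismatch between the oxazaborolidine and the intrinsic preference of the bicycle for convex-face hydride attack, giving poor facial selectivity. Fallback: starting from 22, replace hydride delivery by single-electron reduction under thermodynamic control (SmI2, H2O, Et3N, THF). This should favour the carbinol on the open convex face and rejoins at 23 without new intermediates.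

**Step 24.** The risk is competing osmylation of C6=C7. Fallback: build the diol from the ketone instead. Starting from 25, LiN(iPr)2 and 2-(phenylsulfonyl)-3-phenyloxaziridine give the α-hydroxy ketone F7 (oxygen from the convex face). Excess iPrMgCl with CeCl3 should add anti to the C1 oxygen to give the cis-diol F8. Acetylation gives F9 and DDQ gives the C8 alcohol F10, which is esterified with 32 to rejoin at 35.

## Further compounds

F1 | step 14 | tetrabutylammonium (1S,2S)-1-(1,4-dioxaspiro[4.4]non-6-en-7-yl)-2-{(E)-2-[(4-methoxybenzyl)oxy]ethenyl}-2-methylcyclopropan-1-olate | C1COC2(O1)CCC(=C2)[C@@]3([O-])C[C@@]3(C)/C=C/OCc4ccc(OC)cc4.CCCC[N+](CCCC)(CCCC)CCCC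
F2 | step 14 | tetrabutylammonium C3=C4 enolate (desilylated form of 20) | C1CC2=C([O-])CC(C)=C[C@H](OCc3ccc(OC)cc3)[C@@H]2C14OCCO4.CCCC[N+](CCCC)(CCCC)CCCC
F3 | step 7 | 3-(1,4-dioxaspiro[4.4]non-6-en-7-yl)-2-methyl-3-oxopropyl 2,2-dimethylpropanoate, racemic | CC(COC(=O)C(C)(C)C)C(=O)C1=CC2(CC1)OCCO2
F4 | step 7 | (2Z)-3-(1,4-dioxaspiro[4.4]non-6-en-7-yl)-2-methyl-3-(triethylsilyloxy)prop-2-en-1-yl 2,2-dimethylpropanoate | C1COC2(O1)CCC(=C2)/C(O[Si](CC)(CC)CC)=C(\C)COC(=O)C(C)(C)C
F5 | step 13 | 7-[(1S,2S)-2-methyl-2-[(E)-2-(4,4,5,5-tetramethyl-1,3,2-dioxaborolan-2-yl)ethenyl]-1-(triethylsilyloxy)cyclopropyl]-1,4-dioxaspiro[4.4]non-6-ene | C1COC2(O1)CCC(=C2)[C@@]3(O[Si](CC)(CC)CC)C[C@@]3(C)/C=C/B4OC(C)(C)C(C)(C)O4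
F6 | step 15 | siloxycyclopropane from 20 (CH2 bridging C3 and C4 on the face of H9) | C1C[C@@]23C[C@@]3(O[Si](CC)(CC)CC)CC(C)=C[C@H](OCc4ccc(OC)cc4)[C@@H]2C15OCCO5
F0 | step 16 | none | none
F7 | step 24 | (1S)-1-hydroxy derivative of ketone 25 | O[C@H]1C[C@]2(C)[C@@H](O[Si](C)(C)C(C)(C)C)CC(C)=C[C@H](OCc3ccc(OC)cc3)[C@@H]2C1=O
F8 | step 24 | (1S,10R) cis-diol with C8 PMB ether | O[C@H]1C[C@]2(C)[C@@H](O[Si](C)(C)C(C)(C)C)CC(C)=C[C@H](OCc3ccc(OC)cc3)[C@@H]2[C@]1(O)C(C)C
F9 | step 24 | C1 acetate of F8 | CC(=O)O[C@H]1C[C@]2(C)[C@@H](O[Si](C)(C)C(C)(C)C)CC(C)=C[C@H](OCc3ccc(OC)cc3)[C@@H]2[C@]1(O)C(C)C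
F10 | step 24 | C8 alcohol from F9 | CC(=O)O[C@H]1C[C@]2(C)[C@@H](O[Si](C)(C)C(C)(C)C)CC(C)=C[C@H](O)[C@@H]2[C@]1(O)C(C)C
A1 | alternative 1 | 4-methyl-4-(3-oxopropyl)cyclohexa-2,5-dien-1-one | CC1(CCC=O)C=CC(=O)C=C1
A2 | alternative 1 | cis-fused hydrindenedione with quaternary C3 | C1C[C@]2(C)C=CC(=O)C[C@@H]2C1=O
A3 | alternative 2 | cis-3-(tert-butyldimethylsilyloxy)-2-methyl-7-(triisopropylsilyloxy)cycloheptene (C3=C9 alkene, route locants) | CC1=C[C@H](O[Si](C(C)C)(C(C)C)C(C)C)CCC[C@@H]1O[Si](C)(C)C(C)(C)C
A4 | alternative 2 | cis-fused dichlorocyclobutanone with quaternary C3 | ClC1(Cl)[C@]2(C)[C@@H](O[Si](C)(C)C(C)(C)C)CCC[C@@H](O[Si](C(C)C)(C(C)C)C(C)C)[C@@H]2C1=O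
A5 | alternative 3 | allenyl (siloxyvinyl)cyclopropane with C1/C10 acetonide (alkene geometry and the vinyl-bearing cyclopropane carbon left open) | CC1(C)O[C@@H](CC(C)=C=C)[C@@](O1)(C(C)C)C=C(O[Si](C)(C)C(C)(C)C)C2C[C@H]2C
A6 | alternative 3 | cis-fused bicyclo[5.3.0]decadiene with C8 silyl enol ether, C4 methylene and C1/C10 acetonide | CC1(C)O[C@H]2C[C@]3(C)C(=C)C[C@@H](C)C=C(O[Si](C)(C)C(C)(C)C)[C@@H]3[C@]2(O1)C(C)C
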